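## The problem

Compound 26 is an 8-O-4' neolignan: ring A (3,4-dimethoxyphenyl) sits on C7 of the chain C7–C8–C9, and the oxygen on C8 is the ether oxygen at C4' of ring B, which is flanked by a free phenol at C3' and a methoxy group at C5' and carries a 3-hydroxypropanoyl chain (C7'–C9') at C1'. No ring has to be closed; the work lies in one hindered secondary alkyl aryl ether, two adjacent stereocentres (C7 and C8, both S, the threo pair) and four hydroxyl groups that must all end up free. C8 can control C7, because a C7 ketone next to the C8–O bond is reduced with predictable 1,2-induction, but nothing in the molecule can control C8, so the absolute configuration has to be introduced there. The C8–O–C4' bond is a poor candidate for a late SN2 reaction, since the nucleophile would be a 2,6-disubstituted phenoxide and the electrophile a secondary carbon beside a benzylic centre; it is better made while C8 is still an activated, non-stereogenic carbon. Several groups will not stand rough treatment: the C7 benzylic alcohol para to a methoxy group ionises and epimerises in acid, the β-hydroxy aryl ketone of the C7'–C9' chain dehydrates or undergoes retro-aldol cleavage in base, the electron-rich phenol of ring B is easily oxidised, and every intermediate with a carbonyl group at C7 has an acidic C8–H with a leaving group on C9. Two carbons pass through the ketone level (C7 and C7'), and they have to be told apart. The feature that opens the route is that C8 carries the aryloxy group and two oxygenated one-carbon arms, C7 and C9: with ring A removed both arms are CH2OH, C8 is the prochiral carbon of a 2-aryloxypropane-1,3-diol, and a catalyst that distinguishes the enantiotopic arms sets C8 without making or breaking any bond at C8.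

## Retrosynthesis

**Unmasking (26 from 25 from 24).** The last two operations cut no skeletal bond: the O–benzyl bond of the C3' phenol (26 from 25) and the O–Si bonds at C7 and C9 (25 from 24). A benzyl ether is the one phenol protection that survives aryllithium, hydride and enolate chemistry. Its hydrogenolysis is placed last because it leaves only a volatile by-product beside the polar target. The forward steps must stay near neutral because of the β-hydroxy ketone and the C7 carbinol.

**The C7'–C8' bond (24 back to 19 and 20).** The hydroxypropanoyl chain is cut between C7' and C8', giving aldehyde 19 and the lithium enolate 21 of ethyl acetate 20. The neighbouring cuts are worse. Cutting C1'–C7' would need an aryl metal or an acylation on the fully substituted ring B. Cutting C8'–C9' would mean a hydroxymethylation of a methyl ketone that is hard to stop after one addition. The aldol adduct 22 has the right carbons in the wrong oxidation pattern. Reduction to diol 23 and a benzylic-selective oxidation to 24 correct this. The oxidation requires the other benzylic oxygen, at C7, to be masked, hence the silyl ether in 19, which comes from hydroxy aldehyde 18 and this from dioxolane 17.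

**The C7–H bond (17 from 16).** The C7 stereocentre is traced to ketone 16. C8 is already in place there, and a bulky, non-chelating hydride should add anti to the C8–OAr bond (Felkin–Anh), which gives the threo alcohol. The neighbouring cut, adding ring A to a C7 aldehyde, would give the erythro isomer under the same model, or would depend on chelation to a weakly basic aryl ether oxygen.

**The C7–C1 bond (16 back to 13 and 14).** Ring A is removed as aryllithium 15, made from bromide 14, and the C3 unit becomes Weinreb amide 13. The amide is chosen because it stops cleanly at the ketone. This cut takes away half of the carbon count and leaves a three-carbon unit that carries only ring B. The forward step must not deprotonate C8.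

**Differentiating the arms (13 back to 8).** Amide 13 comes from acid 12, made from alcohol 10 by way of aldehyde 11; 10 comes from acetate 9, and 9 from monoacetate 8. No skeletal bond is cut. The acetate in 8 serves only as a marker: the free arm is silylated and becomes C9, the marked arm is unveiled and oxidised and becomes C7. The forward steps must avoid acyl or silyl migration between the arms, since either would racemise C8.

**The key cut (8 back to 6 and 7).** Removing the acetyl group of 8 gives the achiral diol 6 and vinyl acetate 7. This is the only step that creates absolute configuration, and it asks of the enzyme only that it acylate one enantiotopic hydroxymethyl group. Diol 6 has no stereocentre and is made in four steps.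

**The C8–O bond (6 back to 1 and 2).** The aryl ether is cut at the malonate oxidation level. Bromomalonate 2 is an activated electrophile that even a flanked phenoxide should attack. In 5-hydroxyvanillin 1 the 4-hydroxyl is para to the formyl group and the more acidic, so it is the one that alkylates, giving 3. The aldehyde is then masked (4), the esters are reduced (5), and the phenol is benzylated last (6). Benzylation is placed after the reduction because in 3 and 4 the C–H between the two esters is acidic enough to compete with the phenol for the alkylating agent; in 5 the phenol is the only acidic site.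

## Roads not taken

**Alternative 1:** The cut is the O–C4' bond, made from the alcohol side with ring B still non-aromatic. A rhodium carboxylate catalyst would turn the diazo dione A2 into a carbenoid that inserts into the single free C8–OH of the silylene-protected (7S,8S)-triol A1 and gives the 2-alkoxy-1,3-dione A3. The C8–O bond is never broken, so C8 is retained.
- Merits: both stereocentres would come from one asymmetric dihydroxylation of an E-cinnamyl precursor, so the threo relation is built in and C8 is never alpha to a carbonyl group. In stereochemical security this road is better than the chosen plan, which depends on a diastereoselective reduction for C7.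
- Weak points: A3 must be dehydrogenated to an arene in the presence of a benzylic silyl ether. The two ring oxygens then emerge equivalent, and one must be methylated while the other stays free. The ester must still be turned into the hydroxypropanoyl chain. Insertion into a hindered secondary alcohol also competes with carbenoid dimerisation and rearrangement.
- Comparison: the chosen plan sets against the better stereocontrol a ring B that is aromatic, correctly differentiated at C3', C4' and C5' and already carries the C7' carbon from the first step.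

**Alternative 2:** The cut is the C7–H bond with C8 left racemic. A chiral ruthenium diamine transfer-hydrogenation catalyst with a formate hydride source would reduce the racemic keto ester A4 while C8 equilibrates through the enol, giving the syn hydroxy ester A5 with both centres set in one step.
- Merits: A4 is reachable in two or three steps, the C3 unit needs no protecting-group exchange, and the step is catalytic. Up to the threo stage this road is shorter than the chosen plan and in step economy it is the better one.
- Weak points: syn selectivity and enantioselectivity would depend on an aryloxy group with two ortho substituents, which is bulkier than the usual substrates. A5 has two esters (C9 and the ring B benzoate) that must then be told apart. The benzoate has to be taken down to the aldehyde level before the same three-step chain extension can start. A5 itself is prone to retro-aldol cleavage in base.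
- Comparison: the chosen plan sets C8 under neutral conditions on a small substrate without ring A and can raise the enantiomeric purity through over-acylation. It tunes the C7 reduction independently and keeps the ring B carbonyl at the aldehyde level, orthogonal to the two arms.

**Alternative 3:** The cut is the C7–O bond. A flavin-dependent oxidase of the vanillyl alcohol oxidase type would oxidise the para-alkylphenol of the 7-deoxy phenol A6 to its quinone methide, and hydration at C7 would give the 7-hydroxy ether A7.
- Merits: C7 would be introduced at the right oxidation level at the end, without a C7 ketone, so C8 is never epimerisable and C7 needs no protecting group. In this respect it is more direct than the chosen plan.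
- Weak points: such enzymes are established for small 4-alkylphenols, whereas A6 has a large aryloxy group beside the reacting carbon. The quinone methide can lose a proton from C8 to give an enol ether, which leads to cleavage of the aryl ether. The facial selectivity next to an existing stereocentre is unknown. Ring A must carry a free phenol that is methylated afterwards. Enantiopure A6 still needs its own asymmetric step, so the problem of C8 is not removed.
- Comparison: the chosen plan uses a commercial lipase on a substrate class that it is known to accept, and needs only one source of absolute configuration.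

Key step: step 5

Assumption: the lipase is taken to acetylate the same enantiotopic arm as in 2-O-benzylglycerol, which gives the (S)-monoacetate 8; this is a prediction by analogy and the configuration of 8 is to be confirmed before step 6.

## Route

**Step 1**
Reactants: 1 3,4-dihydroxy-5-methoxybenzaldehyde (5-hydroxyvanillin); 2 diethyl 2-bromomalonate
Product: 3 diethyl 2-(4-formyl-2-hydroxy-6-methoxyphenoxy)malonate
Conditions: NaHCO3 (1.2 equiv), DMF, N2, 40 °C
Reagents that add atoms: none
Why: Williamson ether synthesis (SN2 at the malonate carbon); the weak base ionises only the 4-hydroxyl, which is para to the formyl group and the more acidic one, as in the known selective 4-O-alkylation of 5-hydroxyvanillin, and the activated bromide makes up for the two flanking substituents.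

**Step 2**
Reactants: 3 diethyl 2-(4-formyl-2-hydroxy-6-methoxyphenoxy)malonate
Product: 4 diethyl 2-[4-(1,3-dioxolan-2-yl)-2-hydroxy-6-methoxyphenoxy]malonate
Conditions: ethylene glycol, HC(OEt)3, p-TsOH·H2O (cat.), CH2Cl2, rt
Reagents that add atoms: ethylene glycol, OCCO
Why: Acid-catalysed acetalisation driven by the orthoformate as water scavenger at room temperature masks the aldehyde before the hydride and organolithium steps; any ester exchange or lactonisation onto the free phenol is harmless, because all such esters converge on triol 5 in step 3.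

**Step 3**
Reactants: 4 diethyl 2-[4-(1,3-dioxolan-2-yl)-2-hydroxy-6-methoxyphenoxy]malonate
Product: 5 2-[4-(1,3-dioxolan-2-yl)-2-hydroxy-6-methoxyphenoxy]propane-1,3-diol
Conditions: LiBH4, THF–MeOH, 0 °C → rt; aq. NH4Cl
Reagents that add atoms: none
Why: Borohydride reduction of both malonate esters is the standard entry to 2-aryloxypropane-1,3-diols; the dioxolane and the aryl ethers are inert and the phenol only consumes hydride.

**Step 4**
Reactants: 5 2-[4-(1,3-dioxolan-2-yl)-2-hydroxy-6-methoxyphenoxy]propane-1,3-diol
Product: 6 2-[2-(benzyloxy)-4-(1,3-dioxolan-2-yl)-6-methoxyphenoxy]propane-1,3-diol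
Conditions: BnBr (1.1 equiv), K2CO3, acetone, reflux
Reagents that add atoms: benzyl bromide, BrCc1ccccc1
Why: Chemoselective Williamson O-benzylation of the phenol in the presence of two aliphatic hydroxyls under carbonate conditions; it is placed after the reduction because the acidic malonate C–H of 3 or 4 would compete for the benzyl bromide.

**Step 5**
Reactants: 6 2-[2-(benzyloxy)-4-(1,3-dioxolan-2-yl)-6-methoxyphenoxy]propane-1,3-diol; 7 vinyl acetate
Product: 8 (2S)-2-[2-(benzyloxy)-4-(1,3-dioxolan-2-yl)-6-methoxyphenoxy]-3-hydroxypropyl acetate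
Conditions: Burkholderia cepacia lipase (immobilised), 7 (5 equiv), t-BuOMe, 30 °C
Reagents that add atoms: none
Why: Lipase-catalysed irreversible transesterification, i.e. enantiotopic-group-selective acylation of a prochiral 2-substituted propane-1,3-diol, the reaction type established for 2-O-benzylglycerol. The active-site serine is acetylated by vinyl acetate through a tetrahedral intermediate held in the oxyanion hole, and the acetyl-enzyme passes the acyl group to one of the two enantiotopic hydroxymethyl arms of 6; the vinyl alcohol released tautomerises to acetaldehyde, so the transfer cannot run backwards. One ester C–O bond is formed, no skeletal bond is made and no ring closes. The new stereocentre at C8 is controlled by the enzyme alone: with the aryloxy group held in the large hydrophobic pocket, only one hydroxymethyl arm can reach the acyl serine. The step needs enantiotopic-group selectivity and mono- rather than di-acylation; the first rests on the large size difference between aryloxy and hydrogen at C8, the second on the slower acylation of the monoacetate. Since the minor enantiomer of 8 should be the one converted faster into the achiral diacetate, running slightly past full consumption of 6 should raise the enantiomeric purity of 8. By analogy with 2-O-benzylglycerol the (S)-monoacetate is expected, in which the acetylated arm becomes C7.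

**Step 6**
Reactants: 8 (2S)-monoacetate
Product: 9 (2R)-2-[2-(benzyloxy)-4-(1,3-dioxolan-2-yl)-6-methoxyphenoxy]-3-[(tert-butyldiphenylsilyl)oxy]propyl acetate
Conditions: t-BuPh2SiCl, imidazole, CH2Cl2, 0 °C
Reagents that add atoms: tert-butyl(chloro)diphenylsilane, CC(C)(C)[Si](Cl)(c1ccccc1)c1ccccc1
Why: Imidazole-promoted silylation of the remaining primary hydroxyl at 0 °C fixes the assignment of the arms before 1,3-acyl migration, which would racemise C8, can set in; C8 is untouched and the descriptor becomes R only because CH2OSi outranks CH2OAc.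

**Step 7**
Reactants: 9 (2R)-silyl ether acetate
Product: 10 (2R)-2-[2-(benzyloxy)-4-(1,3-dioxolan-2-yl)-6-methoxyphenoxy]-3-[(tert-butyldiphenylsilyl)oxy]propan-1-ol
Conditions: K2CO3 (cat.), MeOH, 0 °C
Reagents that add atoms: none
Why: Base-catalysed transesterification removes the acetate as methyl acetate; the bulky tert-butyldiphenylsilyl group should not migrate across the 1,3-diol at 0 °C, so the configuration at C8 is kept.

**Step 8**
Reactants: 10 (2R)-alcohol
Product: 12 (2S)-2-[2-(benzyloxy)-4-(1,3-dioxolan-2-yl)-6-methoxyphenoxy]-3-[(tert-butyldiphenylsilyl)oxy]propanoic acid, via (2S)-aldehyde 11 (not isolated)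
Conditions: 2,2,6,6-tetramethylpiperidin-1-oxyl (TEMPO, cat.), NaOCl (cat.), NaClO2, MeCN–phosphate buffer (pH 6.7), 35 °C
Reagents that add atoms: sodium chlorite, [Na+].[O-]Cl=O
Why: Oxoammonium (TEMPO) oxidation to the aldehyde followed in the same flask by Pinnick-type chlorite oxidation to the acid; aldehyde 11 is consumed as it forms, which protects the α-aryloxy stereocentre, and the near-neutral buffer spares the dioxolane and the silyl ether.

**Step 9**
Reactants: 12 (2S)-acid
Product: 13 (2S)-2-[2-(benzyloxy)-4-(1,3-dioxolan-2-yl)-6-methoxyphenoxy]-3-[(tert-butyldiphenylsilyl)oxy]-N-methoxy-N-methylpropanamide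
Conditions: MeNH(OMe)·HCl, N-(3-dimethylaminopropyl)-N'-ethylcarbodiimide hydrochloride, 1-hydroxybenzotriazole, N-methylmorpholine, CH2Cl2, 0 °C → rt
Reagents that add atoms: N,O-dimethylhydroxylamine hydrochloride, CNOC.Cl
Why: Carbodiimide coupling through the benzotriazolyl active ester gives the Weinreb amide; an α-aryloxy acid has no oxazolone pathway for racemisation and the base is weak.

**Step 10**
Reactants: 13 (2S)-Weinreb amide; 14 4-bromo-1,2-dimethoxybenzene
Product: 16 (2S)-2-[2-(benzyloxy)-4-(1,3-dioxolan-2-yl)-6-methoxyphenoxy]-3-[(tert-butyldiphenylsilyl)oxy]-1-(3,4-dimethoxyphenyl)propan-1-one, via 3,4-dimethoxyphenyllithium 15 (not isolated)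
Conditions: 14 (1.5 equiv), n-BuLi, THF, −78 °C; then 13, −78 °C; aq. NH4Cl
Reagents that add atoms: none
Why: Bromine–lithium exchange gives 15, which adds once to the amide to form a stable five-membered lithium chelate that collapses to the ketone only on quench (Weinreb ketone synthesis); the low temperature and the small excess limit deprotonation at C8, whose configuration is carried over.

**Step 11**
Reactants: 16 (2S)-ketone
Product: 17 (1S,2S)-2-[2-(benzyloxy)-4-(1,3-dioxolan-2-yl)-6-methoxyphenoxy]-3-[(tert-butyldiphenylsilyl)oxy]-1-(3,4-dimethoxyphenyl)propan-1-ol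
Conditions: LiBH(sec-Bu)3, THF, −78 °C; aq. NH4Cl
Reagents that add atoms: none
Why: Felkin–Anh 1,2-induction: the bulky, non-chelating hydride attacks C7 anti to the C8–OAr bond and past the C8 hydrogen, which should give the syn (threo) alcohol, here 7S from 8S; the non-coordinating silyl ether on C9 disfavours the chelated pathway.

**Step 12**
Reactants: 17 (1S,2S)-alcohol with dioxolane
Product: 18 3-(benzyloxy)-4-{[(1S,2S)-3-[(tert-butyldiphenylsilyl)oxy]-1-(3,4-dimethoxyphenyl)-1-hydroxypropan-2-yl]oxy}-5-methoxybenzaldehyde
Conditions: pyridinium p-toluenesulfonate (cat.), acetone–H2O, rt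
Reagents that add atoms: water, O
Why: Mild acid-catalysed acetal hydrolysis; the dioxolane of a benzaldehyde should open well before the silyl ether is cleaved or the C7 benzylic alcohol ionises under this weak acid.

**Step 13**
Reactants: 18 hydroxy aldehyde
Product: 19 3-(benzyloxy)-4-{[(1S,2S)-1-[(tert-butyldimethylsilyl)oxy]-3-[(tert-butyldiphenylsilyl)oxy]-1-(3,4-dimethoxyphenyl)propan-2-yl]oxy}-5-methoxybenzaldehyde
Conditions: t-BuMe2SiOTf, 2,6-lutidine, CH2Cl2, −78 °C
Reagents that add atoms: tert-butyldimethylsilyl trifluoromethanesulfonate, CC(C)(C)[Si](C)(C)OS(=O)(=O)C(F)(F)F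
Why: Silyl triflate silylation of the hindered secondary benzylic alcohol; it is placed after step 12 because silyl triflates with pyridine bases attack aldehyde acetals, whereas the non-enolisable aryl aldehyde is inert at −78 °C. Masking C7–OH lets step 16 address the other benzylic alcohol alone.

**Step 14**
Reactants: 19 silyl-protected aldehyde; 20 ethyl acetate
Product: 22 ethyl 3-{3-(benzyloxy)-4-{[(1S,2S)-1-[(tert-butyldimethylsilyl)oxy]-3-[(tert-butyldiphenylsilyl)oxy]-1-(3,4-dimethoxyphenyl)propan-2-yl]oxy}-5-methoxyphenyl}-3-hydroxypropanoate (both epimers at the new carbinol carbon), via lithium enolate of ethyl acetate 21 (not isolated)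
Conditions: 20, LiN(i-Pr)2, THF, −78 °C; then 19, −78 °C; aq. NH4Cl
Reagents that add atoms: none
Why: Aldol addition of the lithium ester enolate to the aryl aldehyde forms the C7'–C8' bond; the new carbinol centre is formed without control, which does not matter because it is oxidised in step 16.

**Step 15**
Reactants: 22 β-hydroxy ester
Product: 23 1-{3-(benzyloxy)-4-{[(1S,2S)-1-[(tert-butyldimethylsilyl)oxy]-3-[(tert-butyldiphenylsilyl)oxy]-1-(3,4-dimethoxyphenyl)propan-2-yl]oxy}-5-methoxyphenyl}propane-1,3-diol (both epimers at C1 of the diol)
Conditions: LiBH4, THF–MeOH, 0 °C → rt; aq. NH4Cl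
Reagents that add atoms: none
Why: Borohydride reduction of the β-hydroxy ester, assisted by the neighbouring alkoxide, gives the 1,3-diol; silyl and benzyl ethers are inert.

**Step 16**
Reactants: 23 1,3-diol
Product: 24 1-{3-(benzyloxy)-4-{[(1S,2S)-1-[(tert-butyldimethylsilyl)oxy]-3-[(tert-butyldiphenylsilyl)oxy]-1-(3,4-dimethoxyphenyl)propan-2-yl]oxy}-5-methoxyphenyl}-3-hydroxypropan-1-one
Conditions: MnO2 (activated, excess), CH2Cl2, rt
Reagents that add atoms: none
Why: Activated manganese dioxide oxidises benzylic secondary alcohols and leaves primary aliphatic alcohols alone; both epimers converge on one ketone, and the only other benzylic oxygen, at C7, is silylated.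

**Step 17**
Reactants: 24 bis-silyl β-hydroxy ketone
Product: 25 1-{3-(benzyloxy)-4-{[(1S,2S)-1-(3,4-dimethoxyphenyl)-1,3-dihydroxypropan-2-yl]oxy}-5-methoxyphenyl}-3-hydroxypropan-1-one
Conditions: n-Bu4NF, AcOH, THF, 0 °C → rt
Reagents that add atoms: none
Why: Fluoride-induced cleavage of both silyl ethers; buffering with acetic acid keeps the medium near neutral, so the β-hydroxy ketone should neither dehydrate nor undergo retro-aldol cleavage.

**Step 18**
Reactants: 25 benzyl-protected triol ketone
Product: 26 1-{4-{[(1S,2S)-1-(3,4-dimethoxyphenyl)-1,3-dihydroxypropan-2-yl]oxy}-3-hydroxy-5-methoxyphenyl}-3-hydroxypropan-1-one (CNP0188882.1)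
Conditions: H2 (1 atm), 10% Pd/C, EtOAc, rt
Reagents that add atoms: none
Why: Hydrogenolysis of a phenolic benzyl ether is much faster in a neutral solvent than reduction of the electron-rich aryl ketone or hydrogenolysis of the C7 benzylic alcohol; the reaction is to be stopped after one equivalent of hydrogen.

## Compound list

1 | 3,4-dihydroxy-5-methoxybenzaldehyde (5-hydroxyvanillin) | COc1cc(C=O)cc(O)c1O | starting material
2 | diethyl 2-bromomalonate | CCOC(=O)C(Br)C(=O)OCC | starting material
3 | diethyl 2-(4-formyl-2-hydroxy-6-methoxyphenoxy)malonate | CCOC(=O)C(Oc1c(O)cc(C=O)cc1OC)C(=O)OCC | intermediate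
4 | diethyl 2-[4-(1,3-dioxolan-2-yl)-2-hydroxy-6-methoxyphenoxy]malonate | CCOC(=O)C(Oc1c(O)cc(C2OCCO2)cc1OC)C(=O)OCC | intermediate
5 | 2-[4-(1,3-dioxolan-2-yl)-2-hydroxy-6-methoxyphenoxy]propane-1,3-diol | OCC(CO)Oc1c(O)cc(C2OCCO2)cc1OC | intermediate
6 | 2-[2-(benzyloxy)-4-(1,3-dioxolan-2-yl)-6-methoxyphenoxy]propane-1,3-diol | OCC(CO)Oc1c(OCc2ccccc2)cc(C2OCCO2)cc1OC | intermediate
7 | vinyl acetate | C=COC(C)=O | starting material
8 | (2S)-2-[2-(benzyloxy)-4-(1,3-dioxolan-2-yl)-6-methoxyphenoxy]-3-hydroxypropyl acetate | CC(=O)OC[C@H](CO)Oc1c(OCc2ccccc2)cc(C2OCCO2)cc1OC | intermediate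
9 | (2R)-2-[2-(benzyloxy)-4-(1,3-dioxolan-2-yl)-6-methoxyphenoxy]-3-[(tert-butyldiphenylsilyl)oxy]propyl acetate | CC(=O)OC[C@H](CO[Si](c1ccccc1)(c1ccccc1)C(C)(C)C)Oc1c(OCc2ccccc2)cc(C2OCCO2)cc1OC | intermediate
10 | (2R)-2-[2-(benzyloxy)-4-(1,3-dioxolan-2-yl)-6-methoxyphenoxy]-3-[(tert-butyldiphenylsilyl)oxy]propan-1-ol | OC[C@H](CO[Si](c1ccccc1)(c1ccccc1)C(C)(C)C)Oc1c(OCc2ccccc2)cc(C2OCCO2)cc1OC | intermediate
11 | (2S)-2-[2-(benzyloxy)-4-(1,3-dioxolan-2-yl)-6-methoxyphenoxy]-3-[(tert-butyldiphenylsilyl)oxy]propanal | O=C[C@H](CO[Si](c1ccccc1)(c1ccccc1)C(C)(C)C)Oc1c(OCc2ccccc2)cc(C2OCCO2)cc1OC | intermediate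
12 | (2S)-2-[2-(benzyloxy)-4-(1,3-dioxolan-2-yl)-6-methoxyphenoxy]-3-[(tert-butyldiphenylsilyl)oxy]propanoic acid | OC(=O)[C@H](CO[Si](c1ccccc1)(c1ccccc1)C(C)(C)C)Oc1c(OCc2ccccc2)cc(C2OCCO2)cc1OC | intermediate
13 | (2S)-2-[2-(benzyloxy)-4-(1,3-dioxolan-2-yl)-6-methoxyphenoxy]-3-[(tert-butyldiphenylsilyl)oxy]-N-methoxy-N-methylpropanamide | CON(C)C(=O)[C@H](CO[Si](c1ccccc1)(c1ccccc1)C(C)(C)C)Oc1c(OCc2ccccc2)cc(C2OCCO2)cc1OC | intermediate
14 | 4-bromo-1,2-dimethoxybenzene | COc1ccc(Br)cc1OC | starting material
15 | 3,4-dimethoxyphenyllithium | COc1ccc([Li])cc1OC | intermediate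
16 | (2S)-2-[2-(benzyloxy)-4-(1,3-dioxolan-2-yl)-6-methoxyphenoxy]-3-[(tert-butyldiphenylsilyl)oxy]-1-(3,4-dimethoxyphenyl)propan-1-one | COc1ccc(C(=O)[C@H](CO[Si](c2ccccc2)(c2ccccc2)C(C)(C)C)Oc2c(OCc3ccccc3)cc(C3OCCO3)cc2OC)cc1OC | intermediate
17 | (1S,2S)-2-[2-(benzyloxy)-4-(1,3-dioxolan-2-yl)-6-methoxyphenoxy]-3-[(tert-butyldiphenylsilyl)oxy]-1-(3,4-dimethoxyphenyl)propan-1-ol | COc1ccc([C@H](O)[C@H](CO[Si](c2ccccc2)(c2ccccc2)C(C)(C)C)Oc2c(OCc3ccccc3)cc(C3OCCO3)cc2OC)cc1OC | intermediate
18 | 3-(benzyloxy)-4-{[(1S,2S)-3-[(tert-butyldiphenylsilyl)oxy]-1-(3,4-dimethoxyphenyl)-1-hydroxypropan-2-yl]oxy}-5-methoxybenzaldehyde | COc1ccc([C@H](O)[C@H](CO[Si](c2ccccc2)(c2ccccc2)C(C)(C)C)Oc2c(OCc3ccccc3)cc(C=O)cc2OC)cc1OC | intermediate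
19 | 3-(benzyloxy)-4-{[(1S,2S)-1-[(tert-butyldimethylsilyl)oxy]-3-[(tert-butyldiphenylsilyl)oxy]-1-(3,4-dimethoxyphenyl)propan-2-yl]oxy}-5-methoxybenzaldehyde | COc1ccc([C@H](O[Si](C)(C)C(C)(C)C)[C@H](CO[Si](c2ccccc2)(c2ccccc2)C(C)(C)C)Oc2c(OCc3ccccc3)cc(C=O)cc2OC)cc1OC | intermediate
20 | ethyl acetate | CCOC(C)=O | starting material
21 | lithium 1-ethoxyethen-1-olate (lithium enolate of ethyl acetate) | [Li]OC(=C)OCC | intermediate
22 | ethyl 3-{3-(benzyloxy)-4-{[(1S,2S)-1-[(tert-butyldimethylsilyl)oxy]-3-[(tert-butyldiphenylsilyl)oxy]-1-(3,4-dimethoxyphenyl)propan-2-yl]oxy}-5-methoxyphenyl}-3-hydroxypropanoate, both epimers at C3 of the propanoate | COc1ccc([C@H](O[Si](C)(C)C(C)(C)C)[C@H](CO[Si](c2ccccc2)(c2ccccc2)C(C)(C)C)Oc2c(OCc3ccccc3)cc(C(O)CC(=O)OCC)cc2OC)cc1OC | intermediate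
23 | 1-{3-(benzyloxy)-4-{[(1S,2S)-1-[(tert-butyldimethylsilyl)oxy]-3-[(tert-butyldiphenylsilyl)oxy]-1-(3,4-dimethoxyphenyl)propan-2-yl]oxy}-5-methoxyphenyl}propane-1,3-diol, both epimers at C1 of the diol | COc1ccc([C@H](O[Si](C)(C)C(C)(C)C)[C@H](CO[Si](c2ccccc2)(c2ccccc2)C(C)(C)C)Oc2c(OCc3ccccc3)cc(C(O)CCO)cc2OC)cc1OC | intermediate
24 | 1-{3-(benzyloxy)-4-{[(1S,2S)-1-[(tert-butyldimethylsilyl)oxy]-3-[(tert-butyldiphenylsilyl)oxy]-1-(3,4-dimethoxyphenyl)propan-2-yl]oxy}-5-methoxyphenyl}-3-hydroxypropan-1-one | COc1ccc([C@H](O[Si](C)(C)C(C)(C)C)[C@H](CO[Si](c2ccccc2)(c2ccccc2)C(C)(C)C)Oc2c(OCc3ccccc3)cc(C(=O)CCO)cc2OC)cc1OC | intermediate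
25 | 1-{3-(benzyloxy)-4-{[(1S,2S)-1-(3,4-dimethoxyphenyl)-1,3-dihydroxypropan-2-yl]oxy}-5-methoxyphenyl}-3-hydroxypropan-1-one | COc1ccc([C@H](O)[C@H](CO)Oc2c(OCc3ccccc3)cc(C(=O)CCO)cc2OC)cc1OC | intermediate
26 | 1-{4-{[(1S,2S)-1-(3,4-dimethoxyphenyl)-1,3-dihydroxypropan-2-yl]oxy}-3-hydroxy-5-methoxyphenyl}-3-hydroxypropan-1-one (CNP0188882.1) | COc1ccc([C@H](O)[C@H](CO)Oc2c(O)cc(C(=O)CCO)cc2OC)cc1OC | target

## Step count and least certain steps

Total step count: 18. Longest linear sequence: 18 steps (1 to 26); compounds 2, 7, 14 and 20 enter as purchased materials.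

**Step 5 (key step).** The discrimination between the enantiotopic arms may be insufficient, or the acyl transfer slow, because the aryloxy group with two ortho substituents is much larger than the benzyloxy group of the model diol and may not sit in the binding pocket as assumed. The sense of the acylation may also be the opposite of the predicted one.
- Fallback: keep the desymmetrisation but run it as an enzymatic hydrolysis. Setting out from 6, acetylation of both arms (Ac2O, pyridine) gives 2-[2-(benzyloxy)-4-(1,3-dioxolan-2-yl)-6-methoxyphenoxy]propane-1,3-diyl diacetate F1.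
- The same lipase, or porcine pancreatic lipase, in phosphate buffer should cleave one enantiotopic ester and give the (2R)-monoacetate F2. This is the enantiomer complementary to 8, in which the free arm is the future C7; it is also the compound to be processed if step 5 itself turns out to give the R enantiomer.
- The free arm of F2 is oxidised as in step 8 to the (2S)-acetoxy acid F3. Coupling as in step 9 gives the (2S)-acetoxy Weinreb amide F4, and methanolysis (K2CO3, MeOH) gives the (2S)-hydroxy Weinreb amide F5.
- Silylation of F5 with t-BuPh2SiCl and imidazole brings the material back to the route at 13.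

**Step 10.** Proton abstraction at C8 by the aryllithium may compete with addition to the hindered amide. This would erode the configurational purity or expel the silyloxy group from C9.
- Fallback: a less basic nucleophile on a more electrophilic carbonyl. Setting out from 10, Parikh–Doering oxidation gives aldehyde 11, isolated this time.
- Addition of 3,4-dimethoxyphenylmagnesium bromide F6 (from 14 and magnesium) at −78 °C gives the (2S)-carbinol F7 as a mixture of C7 epimers.
- Oxidation of F7 with Dess–Martin periodinane returns to the route at 16.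

**Step 11.** The facial selectivity may be poor if a lithium chelate between the C7 carbonyl, the C8 ether oxygen and the ortho oxygens of ring B competes with the Felkin–Anh pathway; that chelate leads to the erythro alcohol.
- Fallback: replace substrate control by catalyst control. Setting out from 16, transfer hydrogenation with RuCl(p-cymene)[(R,R)-TsDPEN] and HCO2H–NEt3 should let the catalyst choose the face of the aryl ketone and give the 7S alcohol, coming back at 17. No new compound is made (entry F0).

**Step 16.** The oxidation on the solid oxidant may be slow, and the β-hydroxy ketone formed may lose water on its surface to give the aryl vinyl ketone.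
- Fallback: protection and a homogeneous oxidant in place of chemoselectivity. Setting out from 23, selective silylation of the primary hydroxyl (t-BuMe2SiCl, imidazole) gives the mono-silyl ether F8.
- Dess–Martin periodinane oxidises the remaining benzylic alcohol to the silyloxy ketone F9.
- The fluoride conditions of step 17 remove all three silyl groups and return to the route at 25.

**Step 18.** Over-reduction is the danger: hydrogenolysis of the C7–O bond, which is activated by the para methoxy group of ring A, or saturation of the aryl ketone before debenzylation is complete.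
- Fallback: change the order of the last two operations so that the benzyl group is removed while the C7 oxygen still carries its bulky silyl group. Setting out from 24, hydrogenolysis gives the phenolic bis-silyl ether F10.
- Buffered fluoride as in step 17 then gives 26.

## Further compounds

F1 | step 5 | 2-[2-(benzyloxy)-4-(1,3-dioxolan-2-yl)-6-methoxyphenoxy]propane-1,3-diyl diacetate | CC(=O)OCC(COC(C)=O)Oc1c(OCc2ccccc2)cc(C2OCCO2)cc1OC
F2 | step 5 | (2R)-2-[2-(benzyloxy)-4-(1,3-dioxolan-2-yl)-6-methoxyphenoxy]-3-hydroxypropyl acetate | OC[C@H](COC(C)=O)Oc1c(OCc2ccccc2)cc(C2OCCO2)cc1OC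
F3 | step 5 | (2S)-3-acetoxy-2-[2-(benzyloxy)-4-(1,3-dioxolan-2-yl)-6-methoxyphenoxy]propanoic acid | OC(=O)[C@H](COC(C)=O)Oc1c(OCc2ccccc2)cc(C2OCCO2)cc1OC
F4 | step 5 | (2S)-2-[2-(benzyloxy)-4-(1,3-dioxolan-2-yl)-6-methoxyphenoxy]-3-[methoxy(methyl)amino]-3-oxopropyl acetate | CON(C)C(=O)[C@H](COC(C)=O)Oc1c(OCc2ccccc2)cc(C2OCCO2)cc1OC
F5 | step 5 | (2S)-2-[2-(benzyloxy)-4-(1,3-dioxolan-2-yl)-6-methoxyphenoxy]-3-hydroxy-N-methoxy-N-methylpropanamide | CON(C)C(=O)[C@H](CO)Oc1c(OCc2ccccc2)cc(C2OCCO2)cc1OC
F6 | step 10 | 3,4-dimethoxyphenylmagnesium bromide | COc1ccc([Mg]Br)cc1OC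
F7 | step 10 | (2S)-2-[2-(benzyloxy)-4-(1,3-dioxolan-2-yl)-6-methoxyphenoxy]-3-[(tert-butyldiphenylsilyl)oxy]-1-(3,4-dimethoxyphenyl)propan-1-ol, both epimers at C1 | COc1ccc(C(O)[C@H](CO[Si](c2ccccc2)(c2ccccc2)C(C)(C)C)Oc2c(OCc3ccccc3)cc(C3OCCO3)cc2OC)cc1OC
F0 | step 11 | none | none
F8 | step 16 | 1-{3-(benzyloxy)-4-{[(1S,2S)-1-[(tert-butyldimethylsilyl)oxy]-3-[(tert-butyldiphenylsilyl)oxy]-1-(3,4-dimethoxyphenyl)propan-2-yl]oxy}-5-methoxyphenyl}-3-[(tert-butyldimethylsilyl)oxy]propan-1-ol, both epimers at C1 | COc1ccc([C@H](O[Si](C)(C)C(C)(C)C)[C@H](CO[Si](c2ccccc2)(c2ccccc2)C(C)(C)C)Oc2c(OCc3ccccc3)cc(C(O)CCO[Si](C)(C)C(C)(C)C)cc2OC)cc1OC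
F9 | step 16 | 1-{3-(benzyloxy)-4-{[(1S,2S)-1-[(tert-butyldimethylsilyl)oxy]-3-[(tert-butyldiphenylsilyl)oxy]-1-(3,4-dimethoxyphenyl)propan-2-yl]oxy}-5-methoxyphenyl}-3-[(tert-butyldimethylsilyl)oxy]propan-1-one | COc1ccc([C@H](O[Si](C)(C)C(C)(C)C)[C@H](CO[Si](c2ccccc2)(c2ccccc2)C(C)(C)C)Oc2c(OCc3ccccc3)cc(C(=O)CCO[Si](C)(C)C(C)(C)C)cc2OC)cc1OC
F10 | step 18 | 1-{4-{[(1S,2S)-1-[(tert-butyldimethylsilyl)oxy]-3-[(tert-butyldiphenylsilyl)oxy]-1-(3,4-dimethoxyphenyl)propan-2-yl]oxy}-3-hydroxy-5-methoxyphenyl}-3-hydroxypropan-1-one | COc1ccc([C@H](O[Si](C)(C)C(C)(C)C)[C@H](CO[Si](c2ccccc2)(c2ccccc2)C(C)(C)C)Oc2c(O)cc(C(=O)CCO)cc2OC)cc1OC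
A1 | alternative 1 | (4S,5S)-2,2-di-tert-butyl-4-(3,4-dimethoxyphenyl)-1,3,2-dioxasilinan-5-ol | COc1ccc([C@H](O[Si]2(C(C)(C)C)C(C)(C)C)[C@H](CO2)O)cc1OC
A2 | alternative 1 | methyl 4-diazo-3,5-dioxocyclohexane-1-carboxylate | COC(=O)C1CC(=O)C(=[N+]=[N-])C(=O)C1
A3 | alternative 1 | methyl 4-{[(4S,5S)-2,2-di-tert-butyl-4-(3,4-dimethoxyphenyl)-1,3,2-dioxasilinan-5-yl]oxy}-3,5-dioxocyclohexane-1-carboxylate | COc1ccc([C@H](O[Si]2(C(C)(C)C)C(C)(C)C)[C@H](CO2)OC2C(=O)CC(C(=O)OC)CC2=O)cc1OC
A4 | alternative 2 | methyl 3-(benzyloxy)-4-{[1-(3,4-dimethoxyphenyl)-3-methoxy-1,3-dioxopropan-2-yl]oxy}-5-methoxybenzoate (racemic) | COc1ccc(C(=O)C(C(=O)OC)Oc2c(OCc3ccccc3)cc(C(=O)OC)cc2OC)cc1OC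
A5 | alternative 2 | methyl 3-(benzyloxy)-4-{[(1S,2R)-1-(3,4-dimethoxyphenyl)-1-hydroxy-3-methoxy-3-oxopropan-2-yl]oxy}-5-methoxybenzoate | COc1ccc([C@H](O)[C@H](C(=O)OC)Oc2c(OCc3ccccc3)cc(C(=O)OC)cc2OC)cc1OC
A6 | alternative 3 | methyl 3-(benzyloxy)-4-{[(2R)-1-hydroxy-3-(4-hydroxy-3-methoxyphenyl)propan-2-yl]oxy}-5-methoxybenzoate | COc1cc(C[C@H](CO)Oc2c(OCc3ccccc3)cc(C(=O)OC)cc2OC)ccc1O
A7 | alternative 3 | methyl 3-(benzyloxy)-4-{[(1S,2S)-1,3-dihydroxy-1-(4-hydroxy-3-methoxyphenyl)propan-2-yl]oxy}-5-methoxybenzoate | COc1cc([C@H](O)[C@H](CO)Oc2c(OCc3ccccc3)cc(C(=O)OC)cc2OC)ccc1O
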